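**Plan** (prostanoid numbering: C1 ester carbon; ring C8–C12 with C9 ketone, C10 CCl, C11 ring CH, C12 acetoxy carbon; C13–C20 octenyl chain)
1. Retrosynthesis: cut the C12 acetate, then C6–C7 (sp2–sp2 coupling), then C7–C8 (formylation of C8), then C10=C11 and C8–C12 together, then C12–C13.
2. Enabling feature: ring atoms C8–C9(=O)–C10(Cl) are 1,3-dichloroacetone that has spent one chlorine and kept the other; C11 (vinylic CH) and C12 (oxygen-bearing quaternary carbon) are the carbonyl and α-carbon of an α-alkoxy aldehyde. The cyclopentenone ring is therefore an aldehyde enamine annulated by that ketone.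
3. Forward: the C11–C20 chain is built first (glycolate allylation, ester to aldehyde), the ring is closed around it in one operation, then C7 and the C1–C6 chain are attached and the C12 ether is exchanged for acetate.
4. Stereochemistry: C12 from a C2-symmetric pyrrolidine that is expelled in the same step; 14Z from (Z)-oct-2-en-1-ol; 7Z from a lithium-chelated enol triflate coupled with retention; 5E from syn-hydroboration of a terminal alkyne.

Key step: step 4

Assumption: the SMILES is read as the (5E,7Z,12R,14Z) isomer, i.e. C6 of the diene chain is cis to the ring carbonyl across C7=C8.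

Step 1
Reactants: 1 (2Z)-oct-2-en-1-ol
Product: 2 (2Z)-1-bromooct-2-ene
Conditions: CBr4, PPh3, CH2Cl2, 0 °C
Reagents that add atoms: carbon tetrabromide, BrC(Br)(Br)Br
Why: Appel bromination of the primary allylic alcohol is an SN2 displacement at carbon without allylic shift, so the Z alkene (C14=C15 of the target) is carried through unchanged.

Step 2
Reactants: 2 (2Z)-1-bromooct-2-ene; 3 ethyl 2-[(4-methoxybenzyl)oxy]acetate
Product: 5 ethyl (4Z)-2-[(4-methoxybenzyl)oxy]dec-4-enoate (racemic), via lithium enolate 4 (not isolated)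
Conditions: LiN(iPr)2, THF, −78 °C; then 2, DMPU, −78 to −30 °C
Reagents that add atoms: none
Why: SN2 alkylation of the chelated lithium enolate of an α-alkoxy ester by a primary allylic bromide forms C12–C13 with the Z alkene intact; the stereocentre formed here is left racemic because it is flattened again in step 4.

Step 3
Reactants: 5 ethyl (4Z)-2-[(4-methoxybenzyl)oxy]dec-4-enoate
Product: 6 (4Z)-2-[(4-methoxybenzyl)oxy]dec-4-enal (racemic)
Conditions: iBu2AlH (1.1 equiv), CH2Cl2, −78 °C; aqueous KNaC4H4O6 work-up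
Reagents that add atoms: none
Why: partial reduction of an α-alkoxy ester with iBu2AlH stops at the chelated aluminium hemiacetal at −78 °C and releases the aldehyde on work-up.

Step 4
Reactants: 6 (4Z)-2-[(4-methoxybenzyl)oxy]dec-4-enal; 7 (2S,5S)-2,5-dimethylpyrrolidine; 8 1,3-dichloropropan-2-one
Product: 12 (4S)-2-chloro-4-[(4-methoxybenzyl)oxy]-4-[(2Z)-oct-2-en-1-yl]cyclopent-2-en-1-one, via enamine 9 (not isolated), via iminium chloride 10 (not isolated), via Mannich base hydrochloride 11 (not isolated)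
Conditions: 7 (1.1 equiv), 4 Å molecular sieves, PhMe, 40 °C; then 8 (2 equiv), MeCN, 0 to 40 °C
Reagents that add atoms: none
Why: Proposed new method: enamine 9 attacks one CH2Cl arm of 8 through C12 (SN2), the α-quaternary iminium ion 10 cannot tautomerise and is captured by the enol of the remaining ClCH2C(=O) arm (intramolecular Mannich reaction), and the ammonium salt 11 loses the amine by E1cB across C10–C11, so the ring, the quaternary carbon and the vinyl chloride arise together and the chlorine of the target is the leaving group that 8 did not use. The closest known reaction types are the Stork alkylation of α,α-disubstituted aldehyde enamines by α-halo ketones and the Fe2(CO)9-mediated [3+2] annulation of α,α'-dibromo ketones with enamines, which ends with the same Mannich closure and amine loss; their merger with a symmetrical dichloro ketone and a chiral amine is new. The ring closes in the 5-(enolendo)-exo-trig mode, the mode of the 1,4-dicarbonyl aldol cyclisation. C12 is the only new stereocentre that survives (C10 and C11 of 11 become sp2): A(1,3) strain is expected to place the two-coordinate ether oxygen cis to nitrogen in 9, the methyl group on the pyrrolidine carbon syn to C12 shields one face, and attack on the open face should give (4S)-12, the arrangement that becomes 12R in the target. The step needs C- over N-alkylation and a single alkylation per molecule of 8; the two α-methyl groups screen nitrogen, 8 is used in excess, and its twofold symmetry means that whichever arm alkylates, the other delivers the chlorine to C10.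

Step 5
Reactants: 12 (4S)-2-chloro-4-[(4-methoxybenzyl)oxy]-4-[(2Z)-oct-2-en-1-yl]cyclopent-2-en-1-one
Product: 15 (Z)-{(5R)-3-chloro-5-[(4-methoxybenzyl)oxy]-5-[(2Z)-oct-2-en-1-yl]-2-oxocyclopent-3-en-1-ylidene}methyl trifluoromethanesulfonate, via lithium dienolate 13 (not isolated), via lithium formyl enolate 14 (not isolated)
Conditions: LiN(SiMe3)2 (1.05 equiv), THF, −78 °C; CF3CH2OCHO, −78 °C; then PhNTf2, −78 to 0 °C
Reagents that add atoms: 2,2,2-trifluoroethyl formate, O=COCC(F)(F)F; N-phenylbis(trifluoromethanesulfonimide), O=S(=O)(N(c1ccccc1)S(=O)(=O)C(F)(F)F)C(F)(F)F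
Why: kinetic deprotonation at C8 (the only enolisable carbon, C12 being quaternary), Claisen formylation with trifluoroethyl formate and O-triflation of the resulting lithium-chelated 1,3-dicarbonyl enolate at its exocyclic oxygen give the enol triflate; the chelate holds that oxygen cis to the C9 carbonyl, which defines the Z geometry of C7=C8.

Step 6
Reactants: 16 methyl hex-5-ynoate
Product: 17 methyl (5E)-6-(4,4,5,5-tetramethyl-1,3,2-dioxaborolan-2-yl)hex-5-enoate
Conditions: pinacolborane (1.2 equiv), Cp2Zr(H)Cl (5 mol %), Et3N (10 mol %), neat, 60 °C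
Reagents that add atoms: pinacolborane, [H]B1OC(C)(C)C(C)(C)O1
Why: zirconium-catalysed hydroboration of the terminal alkyne with pinacolborane is a syn, anti-Markovnikov addition that gives the (E)-alkenylboronate and so sets the 5E alkene.

Step 7
Reactants: 15 (Z)-enol triflate; 17 methyl (5E)-6-(4,4,5,5-tetramethyl-1,3,2-dioxaborolan-2-yl)hex-5-enoate
Product: 18 methyl (5E,7Z)-7-{(5R)-3-chloro-5-[(4-methoxybenzyl)oxy]-5-[(2Z)-oct-2-en-1-yl]-2-oxocyclopent-3-en-1-ylidene}hept-5-enoate
Conditions: Pd(PPh3)4 (5 mol %), K3PO4 (2 equiv), THF–H2O (20:1), rt, dark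
Reagents that add atoms: none
Why: Suzuki–Miyaura coupling of the enol triflate with the (E)-alkenylboronate forms C6–C7 with retention at both sp2 carbons, which carries the 7Z geometry of 15 and the 5E geometry of 17 into the dienone, the C–OTf bond adding to zerovalent palladium before the C–Cl bond of the α-chloroenone.

Step 8
Reactants: 18 methyl (5E,7Z)-7-{(5R)-3-chloro-5-[(4-methoxybenzyl)oxy]-5-[(2Z)-oct-2-en-1-yl]-2-oxocyclopent-3-en-1-ylidene}hept-5-enoate
Product: 19 methyl (5E,7Z)-7-{(5R)-3-chloro-5-hydroxy-5-[(2Z)-oct-2-en-1-yl]-2-oxocyclopent-3-en-1-ylidene}hept-5-enoate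
Conditions: DDQ (1.5 equiv), CH2Cl2–aqueous NaH2PO4/Na2HPO4 buffer pH 7 (10:1), 0 °C to rt
Reagents that add atoms: none
Why: oxidative cleavage of the p-methoxybenzyl ether by DDQ (hydride abstraction, then hydrolysis of the oxocarbenium ion) runs under neutral conditions that leave the alkenes, the ester, the vinyl chloride and the C12 configuration untouched.

Step 9
Reactants: 19 methyl (5E,7Z)-7-{(5R)-3-chloro-5-hydroxy-5-[(2Z)-oct-2-en-1-yl]-2-oxocyclopent-3-en-1-ylidene}hept-5-enoate
Product: 20 methyl (5E,7Z)-7-{(5R)-5-acetoxy-3-chloro-5-[(2Z)-oct-2-en-1-yl]-2-oxocyclopent-3-en-1-ylidene}hept-5-enoate (target)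
Conditions: Ac2O, Et3N, DMAP (0.2 equiv), CH2Cl2, 0 °C to rt, dark
Reagents that add atoms: acetic anhydride, CC(=O)OC(C)=O
Why: DMAP-catalysed acylation of the tertiary alcohol with acetic anhydride takes place at oxygen, so C12 keeps its configuration, and with C8 now sp2 there is no enolate from which the new acetate could be eliminated.

**Compound list**
1 | (2Z)-oct-2-en-1-ol | CCCCC/C=C\CO | starting material
2 | (2Z)-1-bromooct-2-ene | CCCCC/C=C\CBr | intermediate
3 | ethyl 2-[(4-methoxybenzyl)oxy]acetate | CCOC(=O)COCc1ccc(OC)cc1 | starting material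
4 | lithium 1-ethoxy-2-[(4-methoxybenzyl)oxy]ethen-1-olate (formed in the flask) | [Li+].CCOC([O-])=COCc1ccc(OC)cc1 | intermediate
5 | ethyl (4Z)-2-[(4-methoxybenzyl)oxy]dec-4-enoate (racemic) | CCCCC/C=C\CC(OCc1ccc(OC)cc1)C(=O)OCC | intermediate
6 | (4Z)-2-[(4-methoxybenzyl)oxy]dec-4-enal (racemic) | CCCCC/C=C\CC(OCc1ccc(OC)cc1)C=O | intermediate
7 | (2S,5S)-2,5-dimethylpyrrolidine | C[C@H]1CC[C@H](C)N1 | starting material
8 | 1,3-dichloropropan-2-one | ClCC(=O)CCl | starting material
9 | (2S,5S)-1-{(1Z,4Z)-2-[(4-methoxybenzyl)oxy]deca-1,4-dien-1-yl}-2,5-dimethylpyrrolidine (formed in the flask) | C[C@H]1CC[C@H](C)N1/C=C(\OCc2ccc(OC)cc2)C/C=C\CCCCC | intermediate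
10 | (2S,5S)-1-{(2S,4Z)-2-(3-chloro-2-oxopropyl)-2-[(4-methoxybenzyl)oxy]dec-4-en-1-ylidene}-2,5-dimethylpyrrolidin-1-ium chloride (formed in the flask) | C[C@H]1CC[C@H](C)[N+]1=C[C@](OCc2ccc(OC)cc2)(C/C=C\CCCCC)CC(=O)CCl.[Cl-] | intermediate
11 | (4S)-2-chloro-3-[(2S,5S)-2,5-dimethylpyrrolidin-1-yl]-4-[(4-methoxybenzyl)oxy]-4-[(2Z)-oct-2-en-1-yl]cyclopentan-1-one hydrochloride, C2 and C3 unassigned (formed in the flask) | C[C@H]1CC[C@H](C)N1C2C(Cl)C(=O)C[C@@]2(OCc3ccc(OC)cc3)C/C=C\CCCCC.Cl | intermediate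
12 | (4S)-2-chloro-4-[(4-methoxybenzyl)oxy]-4-[(2Z)-oct-2-en-1-yl]cyclopent-2-en-1-one | CCCCC/C=C\C[C@@]1(OCc2ccc(OC)cc2)C=C(Cl)C(=O)C1 | intermediate
13 | lithium (4S)-2-chloro-4-[(4-methoxybenzyl)oxy]-4-[(2Z)-oct-2-en-1-yl]cyclopenta-1(5),2-dien-1-olate (formed in the flask) | [Li+].CCCCC/C=C\C[C@@]1(OCc2ccc(OC)cc2)C=C(Cl)C([O-])=C1 | intermediate
14 | lithium (Z)-{(5R)-3-chloro-5-[(4-methoxybenzyl)oxy]-5-[(2Z)-oct-2-en-1-yl]-2-oxocyclopent-3-en-1-ylidene}methanolate (formed in the flask) | [Li+].CCCCC/C=C\C[C@@]1(OCc2ccc(OC)cc2)C=C(Cl)C(=O)/C1=C\[O-] | intermediate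
15 | (Z)-{(5R)-3-chloro-5-[(4-methoxybenzyl)oxy]-5-[(2Z)-oct-2-en-1-yl]-2-oxocyclopent-3-en-1-ylidene}methyl trifluoromethanesulfonate | CCCCC/C=C\C[C@@]1(OCc2ccc(OC)cc2)C=C(Cl)C(=O)/C1=C\OS(=O)(=O)C(F)(F)F | intermediate
16 | methyl hex-5-ynoate | COC(=O)CCCC#C | starting material
17 | methyl (5E)-6-(4,4,5,5-tetramethyl-1,3,2-dioxaborolan-2-yl)hex-5-enoate | COC(=O)CCC/C=C/B1OC(C)(C)C(C)(C)O1 | intermediate
18 | methyl (5E,7Z)-7-{(5R)-3-chloro-5-[(4-methoxybenzyl)oxy]-5-[(2Z)-oct-2-en-1-yl]-2-oxocyclopent-3-en-1-ylidene}hept-5-enoate | CCCCC/C=C\C[C@@]1(OCc2ccc(OC)cc2)C=C(Cl)C(=O)/C1=C\C=C\CCCC(=O)OC | intermediate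
19 | methyl (5E,7Z)-7-{(5R)-3-chloro-5-hydroxy-5-[(2Z)-oct-2-en-1-yl]-2-oxocyclopent-3-en-1-ylidene}hept-5-enoate | CCCCC/C=C\C[C@@]1(O)C=C(Cl)C(=O)/C1=C\C=C\CCCC(=O)OC | intermediate
20 | methyl (5E,7Z)-7-{(5R)-5-acetoxy-3-chloro-5-[(2Z)-oct-2-en-1-yl]-2-oxocyclopent-3-en-1-ylidene}hept-5-enoate | CCCCC/C=C\C[C@@]1(OC(C)=O)C=C(Cl)C(=O)/C1=C\C=C\CCCC(=O)OC | target

**Count**
Total steps: 9. Longest linear sequence: 8 (steps 1–5 and 7–9; step 6 is a one-step side branch).

**Steps most likely to fail**

1. Step 4 (Proposed new method). What may go wrong: alkylation at nitrogen instead of at C12; loss of facial discrimination if the two enamine geometries interconvert and both alkylate; β-elimination of the C12 ether followed by aromatisation to a furan. The fallback uses known chemistry, sets out from 6 and returns at 12. Aldehyde 6 is O-acylated through its potassium enolate (KN(SiMe3)2, allyl chloroformate, THF, −78 °C) to the allyl enol carbonate F1. Palladium-catalysed decarboxylative asymmetric allylic alkylation (Pd2(dba)3·CHCl3 with the enantiomer of the DACH-phenyl Trost ligand that delivers the 2R product) converts it into the α-allyl aldehyde F2. Wacker oxidation of the terminal alkene (PdCl2, CuCl, O2, DMF–H2O) gives the 1,4-keto aldehyde F3, and aldol condensation (KOH, MeOH, 0 °C) closes the cyclopentenone F4. Weitz–Scheffer epoxidation (H2O2, NaOH, MeOH) gives the epoxy ketone F5, which HCl in THF opens at the α-carbon and dehydrates to 12.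

2. Step 5. What may go wrong: expulsion of the C12 ether from the dienolate on warming; triflation at the ring oxygen; Z to E drift of the enol triflate. The fallback sets out from 12 and returns at 18, replacing formylation and cross-coupling by the aldol route known for 4-oxygenated cyclopentenones. Methyl 5-oxopentanoate is homologated with (triphenylphosphoranylidene)acetaldehyde to methyl (5E)-7-oxohept-5-enoate F6. The lithium enolate of 12 (LiN(iPr)2, THF, −78 °C) adds to it to give the aldol adduct F7. Mesylation (MeSO2Cl, Et3N) gives the mesylate F8, which eliminates with DBU to the C7=C8 dienone as a 7E/7Z pair. Irradiation in benzene is used to equilibrate the pair, and chromatography isolates the 7Z isomer 18.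

3. Step 7. What may go wrong: Z to E isomerisation at C7=C8 through the β-acyl alkenylpalladium intermediate; hydrolysis of the vinylogous acyl triflate by the aqueous base before transmetalation. The fallback sets out from 15 (with 16) and returns at 18; it makes the union without any base by tin transmetalation. Alkyne 16 is hydrostannylated (Bu3SnH, PdCl2(PPh3)2, THF) to the (E)-alkenylstannane F9, which undergoes Stille coupling with 15 (Pd2(dba)3, AsPh3, NMP, rt) to give 18.

**Further compounds**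
F1 | step 4 | allyl (1Z,4Z)-2-[(4-methoxybenzyl)oxy]deca-1,4-dien-1-yl carbonate | C=CCOC(=O)O/C=C(\OCc1ccc(OC)cc1)C/C=C\CCCCC
F2 | step 4 | (2R,4Z)-2-[(4-methoxybenzyl)oxy]-2-(prop-2-en-1-yl)dec-4-enal | C=CC[C@](OCc1ccc(OC)cc1)(C=O)C/C=C\CCCCC
F3 | step 4 | (2S,4Z)-2-[(4-methoxybenzyl)oxy]-2-(2-oxopropyl)dec-4-enal | CC(=O)C[C@](OCc1ccc(OC)cc1)(C=O)C/C=C\CCCCC
F4 | step 4 | (4S)-4-[(4-methoxybenzyl)oxy]-4-[(2Z)-oct-2-en-1-yl]cyclopent-2-en-1-one | CCCCC/C=C\C[C@@]1(OCc2ccc(OC)cc2)C=CC(=O)C1
F5 | step 4 | (4S)-4-[(4-methoxybenzyl)oxy]-4-[(2Z)-oct-2-en-1-yl]-6-oxabicyclo[3.1.0]hexan-2-one (epoxide carbons unassigned) | CCCCC/C=C\C[C@@]1(OCc2ccc(OC)cc2)C2OC2C(=O)C1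
F6 | step 5 | methyl (5E)-7-oxohept-5-enoate | COC(=O)CCC/C=C/C=O
F7 | step 5 | methyl (5E)-7-{(5S)-3-chloro-5-[(4-methoxybenzyl)oxy]-5-[(2Z)-oct-2-en-1-yl]-2-oxocyclopent-3-en-1-yl}-7-hydroxyhept-5-enoate (C7 and ring C1 unassigned) | CCCCC/C=C\C[C@@]1(OCc2ccc(OC)cc2)C=C(Cl)C(=O)C1C(O)/C=C/CCCC(=O)OC
F8 | step 5 | methyl (5E)-7-{(5S)-3-chloro-5-[(4-methoxybenzyl)oxy]-5-[(2Z)-oct-2-en-1-yl]-2-oxocyclopent-3-en-1-yl}-7-(methanesulfonyloxy)hept-5-enoate | CCCCC/C=C\C[C@@]1(OCc2ccc(OC)cc2)C=C(Cl)C(=O)C1C(OS(C)(=O)=O)/C=C/CCCC(=O)OC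
F9 | step 7 | methyl (5E)-6-(tributylstannyl)hex-5-enoate | CCCC[Sn](CCCC)(CCCC)/C=C/CCCC(=O)OC
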